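**Plan**

- Retrosynthesis first removes the four acetyl groups, then cuts the five-membered hydroxy-lactone on ring B at its aryl–C(=O) and C(=O)–O bonds (loss of CO). The enabling feature is that the lactone carbonyl carbon sits on the ring B carbon between the phenol-bearing carbon and the lactol-bearing carbon, so it is one carbon monoxide beyond an ortho-bromo benzaldehyde.
- The seven-membered depsidone ring is then opened at the aryl ester C–O bond and at the diaryl ether C–O bond, giving a ring A 2-fluoro-3-formylbenzoate and a ring B bromo salicylaldehyde.
- Forward: ring A is made by ortho-lithiation/formylation, bromination and alkoxycarbonylation. Ring B is made by O-methylation, bromination, acetal protection, Baeyer–Villiger oxidation, benzylic acetoxylation and ortho-formylation.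
- The rings are joined by SNAr ether formation; the seven-membered lactone closes next and the five-membered hydroxy-lactone last, by carbonylation on the intact depsidone.
- The only stereocentre, the lactol carbon, arises racemic and mobile in the carbonylation. It is set to S by a catalyst-controlled acylative dynamic kinetic resolution (step 17) and carried through the enzymatic deacetylation.

Key step: step 15

Assumption: a free 3-hydroxyphthalide epimerises in solution through its ring-opened formyl acid, so the configuration is fixed as the O-acetyl acylal 26 and the free (S)-lactol 27 is released only in the last step, near neutral pH and in the cold, and collected as it precipitates.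

Step 1
Reactants: 1 1-fluoro-3-methoxy-5-methylbenzene
Product: 3 2-fluoro-6-methoxy-4-methylbenzaldehyde, via aryllithium 2 (not isolated)
Conditions: n-BuLi, THF, −78 °C; DMF; aq. HCl
Reagents that add atoms: N,N-dimethylformamide CN(C)C=O
Why: Directed ortho-metalation, in which the C–H flanked by fluorine and methoxy is the most acidic ring position, so lithiation and DMF quench should place the formyl group only there.

Step 2
Reactants: 3 2-fluoro-6-methoxy-4-methylbenzaldehyde
Product: 4 3-bromo-2-fluoro-6-methoxy-4-methylbenzaldehyde
Conditions: NBS, TFA/MeCN, rt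
Reagents that add atoms: N-bromosuccinimide O=C1CCC(=O)N1Br
Why: Electrophilic aromatic bromination should go para to the methoxy group (and ortho to fluorine), which outweighs the position between methoxy and methyl, both sites being meta to the formyl group.

Step 3
Reactants: 4 3-bromo-2-fluoro-6-methoxy-4-methylbenzaldehyde; 5 carbon monoxide
Product: 6 4-methoxybenzyl 2-fluoro-3-formyl-4-methoxy-6-methylbenzoate
Conditions: Pd(OAc)2 (cat.), Xantphos (cat.), CO (1 atm), 4-methoxybenzyl alcohol, Et3N, toluene, 100 °C
Reagents that add atoms: 4-methoxybenzyl alcohol COc1ccc(CO)cc1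
Why: Palladium-catalysed alkoxycarbonylation (Heck-type carbonylation) of the aryl bromide with a primary alcohol installs the hindered benzoate directly as an acid-labile ester, the meta formyl group being a spectator.

Step 4
Reactants: 7 2,4-dihydroxy-3-methylbenzaldehyde
Product: 8 2-hydroxy-4-methoxy-3-methylbenzaldehyde
Conditions: MeI (1.1 equiv), K2CO3 (1.0 equiv), acetone, rt
Reagents that add atoms: iodomethane CI
Why: Regioselective Williamson O-alkylation, since the 2-hydroxyl is hydrogen-bonded to the formyl group and flanked by the methyl group, so one equivalent of base should methylate only the 4-hydroxyl.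

Step 5
Reactants: 8 2-hydroxy-4-methoxy-3-methylbenzaldehyde
Product: 9 5-bromo-2-hydroxy-4-methoxy-3-methylbenzaldehyde
Conditions: NBS, MeCN, 0 °C
Reagents that add atoms: N-bromosuccinimide O=C1CCC(=O)N1Br
Why: Electrophilic aromatic bromination at C5, which is para to the free hydroxyl and ortho to the methoxy group, whereas C6 is meta to both donors.

Step 6
Reactants: 9 5-bromo-2-hydroxy-4-methoxy-3-methylbenzaldehyde
Product: 10 5-bromo-4-methoxy-2-(methoxymethoxy)-3-methylbenzaldehyde
Conditions: MOMCl, i-Pr2NEt, CH2Cl2, 0 °C to rt
Reagents that add atoms: chloromethyl methyl ether COCCl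
Why: O-Alkylation of the phenol with chloromethyl methyl ether gives an acetal ether that cannot migrate to a neighbouring oxygen later and is removed by acid.

Step 7
Reactants: 10 5-bromo-4-methoxy-2-(methoxymethoxy)-3-methylbenzaldehyde
Product: 12 5-bromo-4-methoxy-2-(methoxymethoxy)-3-methylphenol, via aryl formate 11 (not isolated)
Conditions: mCPBA, CH2Cl2, 0 °C to rt; then K2CO3 (cat.), MeOH, 0 °C
Reagents that add atoms: 3-chloroperoxybenzoic acid OOC(=O)c1cccc(Cl)c1
Why: Baeyer–Villiger (Dakin-type) oxidation in which the electron-rich aryl group, carrying ortho and para alkoxy groups, migrates to oxygen, followed by methanolysis of the aryl formate.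

Step 8
Reactants: 12 5-bromo-4-methoxy-2-(methoxymethoxy)-3-methylphenol
Product: 13 5-bromo-4-methoxy-2-(methoxymethoxy)-3-methylphenyl acetate
Conditions: Ac2O, Et3N, DMAP (cat.), CH2Cl2, rt
Reagents that add atoms: acetic anhydride CC(=O)OC(C)=O
Why: Acetylation of the phenol deactivates the ring so that the following radical bromination is not diverted into nuclear bromination ortho to a free hydroxyl.

Step 9
Reactants: 13 5-bromo-4-methoxy-2-(methoxymethoxy)-3-methylphenyl acetate
Product: 15 3-(acetoxymethyl)-5-bromo-4-methoxy-2-(methoxymethoxy)phenyl acetate, via benzylic bromide 14 (not isolated)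
Conditions: NBS, PhCF3, visible light, 25–30 °C; then KOAc, DMF, rt
Reagents that add atoms: potassium acetate CC(=O)[O-].[K+]
Why: Wohl–Ziegler radical bromination of the only benzylic methyl group at low temperature with immediate SN2 displacement by acetate, so that the electron-rich ortho-alkoxybenzyl bromide is neither stored nor heated.

Step 10
Reactants: 15 3-(acetoxymethyl)-5-bromo-4-methoxy-2-(methoxymethoxy)phenyl acetate
Product: 16 [5-bromo-3-hydroxy-6-methoxy-2-(methoxymethoxy)phenyl]methyl acetate
Conditions: pyrrolidine (1.1 equiv), CH2Cl2, 0 °C
Reagents that add atoms: none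
Why: Chemoselective aminolysis, an aryl acetate being a far better acyl donor than a primary alkyl acetate, so one equivalent of a secondary amine should free only the phenol.

Step 11
Reactants: 16 [5-bromo-3-hydroxy-6-methoxy-2-(methoxymethoxy)phenyl]methyl acetate
Product: 18 [5-bromo-4-formyl-3-hydroxy-6-methoxy-2-(methoxymethoxy)phenyl]methyl acetate, via hydroxymethyl phenol 17 (not isolated)
Conditions: MgCl2, Et3N, (CH2O)n, THF, 65 °C
Reagents that add atoms: paraformaldehyde (formaldehyde) C=O
Why: Magnesium-mediated ortho-formylation (Casnati–Skattebøl), in which the magnesium phenoxide delivers formaldehyde to the single free ortho position and a second formaldehyde oxidises the benzylic alkoxide to the aldehyde by hydride transfer.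

Step 12
Reactants: 18 [5-bromo-4-formyl-3-hydroxy-6-methoxy-2-(methoxymethoxy)phenyl]methyl acetate; 6 4-methoxybenzyl 2-fluoro-3-formyl-4-methoxy-6-methylbenzoate
Product: 19 4-methoxybenzyl 2-[3-(acetoxymethyl)-5-bromo-6-formyl-4-methoxy-2-(methoxymethoxy)phenoxy]-3-formyl-4-methoxy-6-methylbenzoate
Conditions: Cs2CO3, DMF, 70 °C
Reagents that add atoms: none
Why: Nucleophilic aromatic substitution (addition–elimination) at the fluorine-bearing carbon, activated by its ortho formyl and ortho ester groups, should leave the aryl bromide untouched and fixes the ether at the oxygen next to the ring B formyl group because the neighbouring oxygen is still an acetal ether.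

Step 13
Reactants: 19 4-methoxybenzyl 2-[3-(acetoxymethyl)-5-bromo-6-formyl-4-methoxy-2-(methoxymethoxy)phenoxy]-3-formyl-4-methoxy-6-methylbenzoate
Product: 20 2-[3-(acetoxymethyl)-5-bromo-6-formyl-2-hydroxy-4-methoxyphenoxy]-3-formyl-4-methoxy-6-methylbenzoic acid
Conditions: TFA, anisole, CH2Cl2, 0 °C to rt
Reagents that add atoms: none
Why: Acidolysis cleaves the 4-methoxybenzyl ester (SN1 at the benzylic carbon, cation trapped by anisole) and the methoxymethyl acetal in one operation, while the benzylic acetate, whose ring carries a para formyl group, should not ionise.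

Step 14
Reactants: 20 2-[3-(acetoxymethyl)-5-bromo-6-formyl-2-hydroxy-4-methoxyphenoxy]-3-formyl-4-methoxy-6-methylbenzoic acid
Product: 22 (7-bromo-4,6-diformyl-3,8-dimethoxy-1-methyl-11-oxo-11H-dibenzo[b,e][1,4]dioxepin-9-yl)methyl acetate, via mixed anhydride 21 (not isolated)
Conditions: (CF3CO)2O, toluene, 0 °C to rt
Reagents that add atoms: none
Why: Mixed-anhydride lactonisation, in which the trifluoroacetic mixed anhydride of the hindered acid is attacked by the neighbouring phenol to close the seven-membered depsidone ring (7-exo-trig) under acidic conditions that cannot expel the ortho benzylic acetate through a phenoxide.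

Step 15
Reactants: 22 (7-bromo-4,6-diformyl-3,8-dimethoxy-1-methyl-11-oxo-11H-dibenzo[b,e][1,4]dioxepin-9-yl)methyl acetate; 5 carbon monoxide
Product: 24 racemic protected depsidone lactol (the 7-carboxyl of 23 closed onto the 6-formyl carbon as a 3-hydroxyphthalide; both OMe groups and the CH2OAc group retained), via formyl acid 23 (not isolated)
Conditions: Pd(OAc)2 (5 mol %), Xantphos (6 mol %), CO (2 bar), H2O (10 equiv), i-Pr2NEt (2 equiv), 1,4-dioxane, 80 °C; then dilute HCl
Reagents that add atoms: water O
Why: Oxidative addition of Pd(0) into the ring B C–Br bond is followed by migratory insertion of CO and attack of water (or of the hydrate of the neighbouring formyl group) on the acyl-palladium, which forms the aryl–C(=O) bond and the C(=O)–O bond. The closest known reaction type is the palladium-catalysed hydroxy- or alkoxycarbonylation of 2-bromobenzaldehydes to 3-hydroxy- or 3-alkoxyphthalides. The five-membered hydroxy-lactone closes by 5-exo-trig addition of the carboxyl oxygen to the ortho formyl group, that is by ring-chain tautomerism of formyl acid 23. The new lactol stereocentre is under no control here and should arise as a racemic, equilibrating mixture; it is set in step 17. The step needs insertion into C–Br in preference to the benzylic acetate and survival of the seven-membered aryl ester, which the ortho formyl group (activating the bromide and capturing the acyl-palladium intramolecularly), the hindered tertiary amine base and the limited amount of water should secure.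

Step 16
Reactants: 24 racemic protected depsidone lactol
Product: 25 racemic diphenol lactol (24 without its two O-methyl groups; CH2OAc retained)
Conditions: BCl3, CH2Cl2, −78 to −20 °C; then H2O
Reagents that add atoms: none
Why: Chelation-assisted ether cleavage, in which boron trichloride binds between each methoxy oxygen and its ortho carbonyl (the ring A formyl group and the ring B lactone carbonyl) and should remove only these two methyl groups at low temperature.

Step 17
Reactants: 25 racemic diphenol lactol
Product: 26 (S)-tetraacetate (25 acetylated at both phenols and at the lactol oxygen; lactol carbon S)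
Conditions: Ac2O (6 equiv), benzotetramisole (10 mol %, the enantiomer that delivers the S acylal), i-Pr2NEt, CHCl3, 0 °C
Reagents that add atoms: acetic anhydride CC(=O)OC(C)=O
Why: Acylative dynamic kinetic resolution, in which the lactol epimerises through its ring-opened formyl carboxylate under amine base while the chiral isothiourea acyl-transfer catalyst acetylates one lactol enantiomer faster, so the S configuration is set by the catalyst and the two phenols are acetylated alongside.

Step 18
Reactants: 26 (S)-tetraacetate
Product: 27 (S)-salazinic acid (target)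
Conditions: immobilised Candida antarctica lipase B, phosphate buffer pH 6.5/MTBE, 5–10 °C
Reagents that add atoms: none
Why: Lipase-catalysed ester hydrolysis cleaves all four acetates at the acyl–oxygen bond near neutral pH, so the C–O bond at the lactol carbon is never broken and the S configuration should be retained while the sparingly soluble product precipitates.

**Compound list**

1 | 1-fluoro-3-methoxy-5-methylbenzene (3-fluoro-5-methylanisole, commercial) | COc1cc(C)cc(F)c1 | starting material
2 | (2-fluoro-6-methoxy-4-methylphenyl)lithium | COc1cc(C)cc(F)c1[Li] | intermediate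
3 | 2-fluoro-6-methoxy-4-methylbenzaldehyde | COc1cc(C)cc(F)c1C=O | intermediate
4 | 3-bromo-2-fluoro-6-methoxy-4-methylbenzaldehyde | COc1cc(C)c(Br)c(F)c1C=O | intermediate
5 | carbon monoxide | [C-]#[O+] | starting material
6 | 4-methoxybenzyl 2-fluoro-3-formyl-4-methoxy-6-methylbenzoate | COc1ccc(COC(=O)c2c(C)cc(OC)c(C=O)c2F)cc1 | intermediate
7 | 2,4-dihydroxy-3-methylbenzaldehyde (commercial; the formylation product of 2-methylresorcinol) | Cc1c(O)ccc(C=O)c1O | starting material
8 | 2-hydroxy-4-methoxy-3-methylbenzaldehyde | COc1ccc(C=O)c(O)c1C | intermediate
9 | 5-bromo-2-hydroxy-4-methoxy-3-methylbenzaldehyde | COc1c(Br)cc(C=O)c(O)c1C | intermediate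
10 | 5-bromo-4-methoxy-2-(methoxymethoxy)-3-methylbenzaldehyde | COCOc1c(C)c(OC)c(Br)cc1C=O | intermediate
11 | 5-bromo-4-methoxy-2-(methoxymethoxy)-3-methylphenyl formate | COCOc1c(C)c(OC)c(Br)cc1OC=O | intermediate
12 | 5-bromo-4-methoxy-2-(methoxymethoxy)-3-methylphenol | COCOc1c(C)c(OC)c(Br)cc1O | intermediate
13 | 5-bromo-4-methoxy-2-(methoxymethoxy)-3-methylphenyl acetate | COCOc1c(C)c(OC)c(Br)cc1OC(C)=O | intermediate
14 | 5-bromo-3-(bromomethyl)-4-methoxy-2-(methoxymethoxy)phenyl acetate | COCOc1c(CBr)c(OC)c(Br)cc1OC(C)=O | intermediate
15 | 3-(acetoxymethyl)-5-bromo-4-methoxy-2-(methoxymethoxy)phenyl acetate | COCOc1c(COC(C)=O)c(OC)c(Br)cc1OC(C)=O | intermediate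
16 | [5-bromo-3-hydroxy-6-methoxy-2-(methoxymethoxy)phenyl]methyl acetate | COCOc1c(COC(C)=O)c(OC)c(Br)cc1O | intermediate
17 | [5-bromo-3-hydroxy-4-(hydroxymethyl)-6-methoxy-2-(methoxymethoxy)phenyl]methyl acetate | COCOc1c(COC(C)=O)c(OC)c(Br)c(CO)c1O | intermediate
18 | [5-bromo-4-formyl-3-hydroxy-6-methoxy-2-(methoxymethoxy)phenyl]methyl acetate | COCOc1c(COC(C)=O)c(OC)c(Br)c(C=O)c1O | intermediate
19 | 4-methoxybenzyl 2-[3-(acetoxymethyl)-5-bromo-6-formyl-4-methoxy-2-(methoxymethoxy)phenoxy]-3-formyl-4-methoxy-6-methylbenzoate | COc1ccc(COC(=O)c2c(C)cc(OC)c(C=O)c2Oc2c(OCOC)c(COC(C)=O)c(OC)c(Br)c2C=O)cc1 | intermediate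
20 | 2-[3-(acetoxymethyl)-5-bromo-6-formyl-2-hydroxy-4-methoxyphenoxy]-3-formyl-4-methoxy-6-methylbenzoic acid | Cc1cc(OC)c(C=O)c(Oc2c(O)c(COC(C)=O)c(OC)c(Br)c2C=O)c1C(=O)O | intermediate
21 | mixed trifluoroacetic anhydride of acid 20 | Cc1cc(OC)c(C=O)c(Oc2c(O)c(COC(C)=O)c(OC)c(Br)c2C=O)c1C(=O)OC(=O)C(F)(F)F | intermediate
22 | (7-bromo-4,6-diformyl-3,8-dimethoxy-1-methyl-11-oxo-11H-dibenzo[b,e][1,4]dioxepin-9-yl)methyl acetate (depsidone ortho-bromo aldehyde) | Cc1cc(OC)c(C=O)c2c1C(=O)Oc1c(COC(C)=O)c(OC)c(Br)c(C=O)c1O2 | intermediate
23 | 9-(acetoxymethyl)-4,6-diformyl-3,8-dimethoxy-1-methyl-11-oxo-11H-dibenzo[b,e][1,4]dioxepine-7-carboxylic acid (ring-opened formyl acid) | Cc1cc(OC)c(C=O)c2c1C(=O)Oc1c(COC(C)=O)c(OC)c(C(=O)O)c(C=O)c1O2 | intermediate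
24 | racemic protected depsidone lactol: 3-hydroxyphthalide fused to ring B (carbonyl at the former C–Br carbon, lactol carbon from the ring B formyl group), ring A 3-OMe and 4-CHO, ring B 8-OMe and 9-CH2OAc | Cc1cc(OC)c(C=O)c2c1C(=O)Oc1c(COC(C)=O)c(OC)c3c(c1O2)C(O)OC3=O | intermediate
25 | racemic diphenol lactol: 24 with both methyl ethers cleaved, CH2OAc retained | Cc1cc(O)c(C=O)c2c1C(=O)Oc1c(COC(C)=O)c(O)c3c(c1O2)C(O)OC3=O | intermediate
26 | (S)-tetraacetate: 25 acetylated at both phenols and at the lactol oxygen, lactol carbon S | Cc1cc(OC(C)=O)c(C=O)c2c1C(=O)Oc1c(COC(C)=O)c(OC(C)=O)c3c(c1O2)[C@@H](OC(C)=O)OC3=O | intermediate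
27 | (S)-salazinic acid, CNP0166154.1 | Cc1cc(O)c(C=O)c2c1C(=O)Oc1c(CO)c(O)c3c(c1O2)[C@@H](O)OC3=O | target

**Count**

Total steps: 18. Longest linear sequence: 15 steps (7 to 27, steps 4–18); the ring A branch (steps 1–3) joins at step 12.

**Steps most likely to fail**

Step 15. The process at risk is hydrolytic opening of the seven-membered aryl ester by water and amine at 80 °C, or oxidative addition so slow at the doubly ortho-substituted C–Br bond that palladium begins to insert into the benzylic acetate. The fallback sets out from 22 and separates carbonylation from hydrolysis. Under anhydrous conditions 22 would be treated with 2,4,6-trichlorophenyl formate, Pd(OAc)2/Xantphos and Et3N in toluene, an aryloxycarbonylation in which carbon monoxide is released from the formate in the flask. This should give the 2,4,6-trichlorophenyl ester F1. Brief stirring of F1 in THF/pH 7 buffer at room temperature should hydrolyse this activated ester with help from the neighbouring formyl hydrate and close the lactol, so the sequence comes back to the route at 24.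

Step 17. The process at risk is an uncatalysed acetylation through the ring-opened formyl carboxylate, or acetylation outrunning epimerisation of the lactol, so that the acylal forms with poor enantiomeric purity. The fallback sets out from 25 and uses an enzyme for the resolution as well. Lipase-mediated acylative dynamic kinetic resolution with vinyl acetate in THF/MTBE and a trace of Et3N, with a lipase selected for S preference, should acetylate only the lactol oxygen and leave the hydrogen-bonded phenols free, giving the (S)-lactol monoacetate F2. The step 18 conditions then remove the two acetates of F2, and the sequence comes back to the route at 27.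

Step 16. The process at risk is ionisation of the benzylic acetate by the Lewis acid, with partial loss of the acetate as a benzylic chloride alongside the wanted demethylation. The fallback sets out from 24 and drives this loss to completion instead of resisting it. Excess BCl3 at 0 °C should give the racemic benzylic chloride F3 with both phenols free. Warming F3 in aqueous acetone should hydrolyse the ortho-hydroxybenzyl chloride, through the ortho-quinone methide, to racemic salazinic acid F4. F4 is then submitted to the step 17 conditions with one more equivalent of acetic anhydride, which acetylates the primary alcohol as well, so the sequence comes back to the route at 26.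

**Further compounds**

F1 | step 15 | 2,4,6-trichlorophenyl 9-(acetoxymethyl)-4,6-diformyl-3,8-dimethoxy-1-methyl-11-oxo-11H-dibenzo[b,e][1,4]dioxepine-7-carboxylate | Cc1cc(OC)c(C=O)c2c1C(=O)Oc1c(COC(C)=O)c(OC)c(C(=O)Oc3c(Cl)cc(Cl)cc3Cl)c(C=O)c1O2
F2 | step 17 | (S)-lactol monoacetate of 25 (phenols free, CH2OAc retained) | Cc1cc(O)c(C=O)c2c1C(=O)Oc1c(COC(C)=O)c(O)c3c(c1O2)[C@@H](OC(C)=O)OC3=O
F3 | step 16 | racemic benzylic chloride (25 with CH2Cl in place of CH2OAc) | Cc1cc(O)c(C=O)c2c1C(=O)Oc1c(CCl)c(O)c3c(c1O2)C(O)OC3=O
F4 | step 16 | racemic salazinic acid | Cc1cc(O)c(C=O)c2c1C(=O)Oc1c(CO)c(O)c3c(c1O2)C(O)OC3=O
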